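**Plan**

Target: procyanidin B3 3,3'-di-O-gallate, (2R,3S,4S,2'R,3'S). The upper flavan is numbered O1, C2–C4, C4a–C8a (rings A, C, B), the lower flavan is primed (rings D, F, E), and the interflavan bond is C4–C8'.
Cuts, in order: the benzyl groups and the O3' ester; then C3–C4 together with O1–C2, which opens ring C; then C4–C8' (aryllithium plus aldehyde); and, in the alkene piece, the vinyl C–O bond.
Enabling feature: ring C runs from the phenolic O1 on ring A to the diaryl-substituted C4. It carries ring B (C2), the galloyloxy group (C3) and ring D (C4) all-trans, which maps onto the oxadiene O1=C8a–C4a=C4 and an (E)-alkene C2=C3.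
Forward: rings D, F and E come intact from (+)-catechin and ring A from 2,4,6-trihydroxybenzaldehyde. Rings A and D are joined at C4, and ring C, the only ring built, is closed by the cycloaddition, which brings the hindered C3 ester with it.
Stereochemistry: C2' and C3' come from catechin, C2/C3 trans from the (E)-alkene, and C4 from the endo transition state on the (E)-methide. The absolute sense comes from a chiral Brønsted acid acting together with the lower unit.

Key step: step 11

Assumption: no model predicts which antipode of the acid reinforces the facial bias of the lower unit on this new substrate pair, so the acid is defined only as the matched one; both antipodes are equally available.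

**Step 1**
Reactants: 1 (+)-catechin
Product: 2 5,7,3',4'-tetra-O-benzyl-(+)-catechin (2R,3S)
Conditions: BnBr (4.4 equiv), K2CO3, DMF, 0 °C to rt
Reagents that add atoms: benzyl bromide, BrCc1ccccc1
Why: Williamson ether synthesis, in which K2CO3 deprotonates only the four phenols, so the secondary hydroxyl stays free and both stereocentres are untouched.

**Step 2**
Reactants: 2 5,7,3',4'-tetra-O-benzyl-(+)-catechin
Product: 3 3-O-(tert-butyldimethylsilyl)-5,7,3',4'-tetra-O-benzylcatechin (2R,3S)
Conditions: TBSCl, imidazole, DMF, rt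
Reagents that add atoms: tert-butyldimethylsilyl chloride, CC(C)(C)[Si](C)(C)Cl
Why: Imidazole-promoted silylation of a secondary alcohol, which masks O3' against the organolithium of step 6 and against intramolecular capture of C4 in step 11.

**Step 3**
Reactants: 3 3-O-TBS-tetra-O-benzylcatechin
Product: 4 8-bromo-3-O-TBS-5,7,3',4'-tetra-O-benzylcatechin (2R,3S)
Conditions: NBS (1.0 equiv), CH2Cl2, −78 °C to rt
Reagents that add atoms: N-bromosuccinimide, O=C1CCC(=O)N1Br
Why: Electrophilic aromatic bromination, for which C8' is the most nucleophilic position of a 5,7-dialkoxyflavan, while one equivalent of NBS at low temperature leaves C6' and ring E alone.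

**Step 4**
Reactants: 5 2,4,6-trihydroxybenzaldehyde
Product: 6 2,4-bis(benzyloxy)-6-hydroxybenzaldehyde
Conditions: BnBr (2.0 equiv), K2CO3, DMF, rt
Reagents that add atoms: benzyl bromide, BrCc1ccccc1
Why: Williamson ether synthesis that stops at the diether, because the last ortho hydroxyl is hydrogen-bonded to the formyl oxygen and is the least acidic and least nucleophilic of the three.

**Step 5**
Reactants: 6 2,4-bis(benzyloxy)-6-hydroxybenzaldehyde
Product: 7 2-(allyloxy)-4,6-bis(benzyloxy)benzaldehyde
Conditions: allyl bromide, K2CO3, DMF, 50 °C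
Reagents that add atoms: allyl bromide, C=CCBr
Why: Williamson ether synthesis under firmer conditions; the chelated phenol must be capped because it would protonate the aryllithium of step 6, and allyl is chosen because it leaves under neutral conditions that spare benzyl, silyl and the acid-labile carbinol.

**Step 6**
Reactants: 4 8-bromo-3-O-TBS-tetra-O-benzylcatechin; 7 2-(allyloxy)-4,6-bis(benzyloxy)benzaldehyde
Product: 9 O8a-allyl diarylcarbinol (both carbinol epimers; 2'R,3'S), via 8-lithioflavan 8 (not isolated)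
Conditions: n-BuLi (1.05 equiv), THF, −78 °C; then 7 (1.2 equiv), −78 to −20 °C; aq NaHCO3
Reagents that add atoms: n-butyllithium, CCCC[Li] (gives the lithium of 8; no atom of it stays in 9)
Why: Bromine–lithium exchange followed by 1,2-addition of the aryllithium to the aldehyde forms C4–C8'; the carbinol centre arises without control, which is immaterial because it becomes trigonal in step 11.

**Step 7**
Reactants: 9 O8a-allyl diarylcarbinol
Product: 10 diarylcarbinol with free O1–H on ring A (both carbinol epimers; 2'R,3'S)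
Conditions: Pd(PPh3)4 (5 mol %), morpholine, THF, rt; Et3N-deactivated silica, used promptly
Reagents that add atoms: none
Why: Tsuji–Trost-type deallylation, in which zerovalent palladium ionises the aryl allyl ether and morpholine takes up the allyl unit under non-acidic conditions that do not ionise the carbinol.

**Step 8**
Reactants: 11 3,4-bis(benzyloxy)benzaldehyde
Product: 12 (E)-2-{2-[3,4-bis(benzyloxy)phenyl]ethenyl}-4,4,5,5-tetramethyl-1,3,2-dioxaborolane
Conditions: CH2(Bpin)2 (1.2 equiv), lithium 2,2,6,6-tetramethylpiperidide (from n-BuLi and the amine), THF, 0 °C; then 11, −78 °C to rt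
Reagents that add atoms: bis(pinacolatoboryl)methane, CC1(C)OB(CB2OC(C)(C)C(C)(C)O2)OC1(C)C
Why: Boron–Wittig olefination, in which the lithiated geminal bis(boronate) adds to the aldehyde and syn boron–oxygen elimination from the less crowded adduct gives the (E)-alkenylboronate.

**Step 9**
Reactants: 12 (E)-styryl pinacol boronate
Product: 13 potassium (E)-{2-[3,4-bis(benzyloxy)phenyl]ethenyl}trifluoroborate
Conditions: KHF2, MeOH/H2O, rt
Reagents that add atoms: potassium hydrogen difluoride (KHF2), [K+].[F-].F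
Why: Ligand exchange of a pinacol boronate with KHF2 gives the crystalline, air-stable trifluoroborate without touching the alkene geometry.

**Step 10**
Reactants: 13 potassium (E)-styryltrifluoroborate; 14 3,4,5-tris(benzyloxy)benzoic acid
Product: 15 (E)-2-[3,4-bis(benzyloxy)phenyl]ethenyl 3,4,5-tris(benzyloxy)benzoate
Conditions: CuBr (10 mol %), 4-(dimethylamino)pyridine (20 mol %), 4 Å MS, O2 (1 atm), MeCN, 60 °C
Reagents that add atoms: none
Why: Chan–Lam–Evans-type oxidative C–O coupling of a carboxylic acid with an alkenyltrifluoroborate, in which transmetallation to copper and reductive elimination both retain the alkene geometry, so the (E)-enol ester results.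

**Step 11**
Reactants: 10 diarylcarbinol; 15 (E)-styryl gallate
Product: 17 (2R,3S,4S,2'R,3'S)-dimer carrying the C3 tri-O-benzylgallate plus the O3' silyl ether plus eleven benzyl ethers, via ring A ortho-quinone methide 16 (not isolated)
Conditions: 15 (3 equiv), 3,3'-bis(2,4,6-triisopropylphenyl)-1,1'-binaphthyl-2,2'-diyl N-(trifluoromethylsulfonyl)phosphoramide (10 mol %, the matched antipode), 5 Å MS, toluene, −20 to 0 °C, 10 added slowly by syringe pump
Reagents that add atoms: none
Why: Proposed new method: the strong chiral Brønsted acid ionises the doubly benzylic C4–OH of 10 and, after loss of the O1 proton, holds the (E)-ortho-quinone methide 16 at O1 (a hydrogen bond shading into a contact ion pair), so that the 1-oxadiene O1=C8a–C4a=C4 takes up 15 in an inverse-demand, concerted but asynchronous oxa-[4+2] cycloaddition in which C3–C4 runs ahead of O1–C2 and rearomatisation of ring A pays for the step. The closest known reaction type is the chiral phosphoric acid or N-triflylphosphoramide catalysed [4+2] addition of ortho-quinone methides formed in situ to styrenes and enol derivatives; the N-triflylphosphoramide is preferred because 15 offers no N–H or O–H for the phosphoryl oxygen of a phosphoric acid to grip, so only the electrophile can be activated, and what is new is the beta-acyloxystyrene partner and the tetra-ortho-substituted methide. Ring C closes as the six-membered ring of the [4+2] array (in the stepwise limit, 6-exo-trig capture of the para-benzyloxybenzylic C2 by O1). The regiochemistry (C3 to C4, C2 to O1) rests on the para-benzyloxy group of ring B, which carries positive charge at C2 far better than the ester-bound oxygen could at C3, matched with C4 as the electrophilic end of the oxadiene. C2 and C3 become trans because the (E)-alkene adds suprafacially and because the gallate carbonyl, leaning on the developing charge at C2 from the C3–O side, leaves O1 only the anti trajectory, while C4 becomes cis to C2 and trans to C3 because ring B lies endo under the oxadiene and ring D holds the outer position of the (E)-methide. The absolute sense depends on which face of C4 is open, which is decided by the catalyst pocket on the unhindered O1/C8 edge together with the twisted ring D, whose C7' benzyloxy and ring F flanks differ, and a wrong-face adduct would be a diastereomer removable by chromatography.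

**Step 12**
Reactants: 17 silylated dimer monogallate
Product: 18 O3' alcohol of the dimer (2R,3S,4S,2'R,3'S)
Conditions: HF·pyridine, extra pyridine, THF, 0 °C to rt
Reagents that add atoms: none
Why: Fluoride-driven cleavage of the silyl ether under buffered, weakly acidic conditions that leave the C3 gallate, the benzyl ethers and the C4–C8' bond alone.

**Step 13**
Reactants: 18 O3' alcohol; 14 3,4,5-tris(benzyloxy)benzoic acid
Product: 19 tetradeca-O-benzyl procyanidin B3 3,3'-di-O-gallate (2R,3S,4S,2'R,3'S)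
Conditions: DCC, 4-(dimethylamino)pyridine, CH2Cl2, rt
Reagents that add atoms: none
Why: Steglich esterification, the usual way to galloylate O3 of benzylated flavan-3-ols and their dimers; C3' keeps its configuration because only the O–H bond is broken.

**Step 14**
Reactants: 19 tetradeca-O-benzyl digallate
Product: 20 procyanidin B3 3,3'-di-O-gallate (target)
Conditions: H2 (1 atm), Pd(OH)2/C, THF/MeOH/H2O, rt; filtration, lyophilisation
Reagents that add atoms: none
Why: Catalytic hydrogenolysis of the fourteen O-benzyl groups, under which the aryl esters, the cyclic benzylic C2–O1 bonds and the C4–C8' bond of procyanidins persist at atmospheric pressure.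

**Compound list**

1 | (+)-catechin, (2R,3S) | O[C@H]1Cc2c(O)cc(O)cc2O[C@@H]1c1ccc(O)c(O)c1 | starting material
2 | 5,7,3',4'-tetra-O-benzyl-(+)-catechin | O[C@H]1Cc2c(OCc3ccccc3)cc(OCc3ccccc3)cc2O[C@@H]1c1ccc(OCc2ccccc2)c(OCc2ccccc2)c1 | intermediate
3 | 3-O-TBS-5,7,3',4'-tetra-O-benzylcatechin | CC(C)(C)[Si](C)(C)O[C@H]1Cc2c(OCc3ccccc3)cc(OCc3ccccc3)cc2O[C@@H]1c1ccc(OCc2ccccc2)c(OCc2ccccc2)c1 | intermediate
4 | 8-bromo-3-O-TBS-5,7,3',4'-tetra-O-benzylcatechin | CC(C)(C)[Si](C)(C)O[C@H]1Cc2c(OCc3ccccc3)cc(OCc3ccccc3)c(Br)c2O[C@@H]1c1ccc(OCc2ccccc2)c(OCc2ccccc2)c1 | intermediate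
5 | 2,4,6-trihydroxybenzaldehyde | O=Cc1c(O)cc(O)cc1O | starting material
6 | 2,4-bis(benzyloxy)-6-hydroxybenzaldehyde | O=Cc1c(O)cc(OCc2ccccc2)cc1OCc1ccccc1 | intermediate
7 | 2-(allyloxy)-4,6-bis(benzyloxy)benzaldehyde | O=Cc1c(OCC=C)cc(OCc2ccccc2)cc1OCc1ccccc1 | intermediate
8 | 8-lithio-3-O-TBS-5,7,3',4'-tetra-O-benzylcatechin (not isolated) | CC(C)(C)[Si](C)(C)O[C@H]1Cc2c(OCc3ccccc3)cc(OCc3ccccc3)c([Li])c2O[C@@H]1c1ccc(OCc2ccccc2)c(OCc2ccccc2)c1 | intermediate
9 | [2-(allyloxy)-4,6-bis(benzyloxy)phenyl][(2R,3S)-5,7-bis(benzyloxy)-2-[3,4-bis(benzyloxy)phenyl]-3-(TBSO)chroman-8-yl]methanol, carbinol epimers | OC(c1c(OCC=C)cc(OCc2ccccc2)cc1OCc1ccccc1)c1c(OCc2ccccc2)cc(OCc2ccccc2)c2c1O[C@H](c1ccc(OCc3ccccc3)c(OCc3ccccc3)c1)[C@@H](O[Si](C)(C)C(C)(C)C)C2 | intermediate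
10 | [2,4-bis(benzyloxy)-6-hydroxyphenyl][(2R,3S)-5,7-bis(benzyloxy)-2-[3,4-bis(benzyloxy)phenyl]-3-(TBSO)chroman-8-yl]methanol, carbinol epimers | OC(c1c(O)cc(OCc2ccccc2)cc1OCc1ccccc1)c1c(OCc2ccccc2)cc(OCc2ccccc2)c2c1O[C@H](c1ccc(OCc3ccccc3)c(OCc3ccccc3)c1)[C@@H](O[Si](C)(C)C(C)(C)C)C2 | intermediate
11 | 3,4-bis(benzyloxy)benzaldehyde | O=Cc1ccc(OCc2ccccc2)c(OCc2ccccc2)c1 | starting material
12 | (E)-2-{2-[3,4-bis(benzyloxy)phenyl]ethenyl}-4,4,5,5-tetramethyl-1,3,2-dioxaborolane | CC1(C)OB(/C=C/c2ccc(OCc3ccccc3)c(OCc3ccccc3)c2)OC1(C)C | intermediate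
13 | potassium (E)-{2-[3,4-bis(benzyloxy)phenyl]ethenyl}trifluoroborate | [K+].F[B-](F)(F)/C=C/c1ccc(OCc2ccccc2)c(OCc2ccccc2)c1 | intermediate
14 | 3,4,5-tris(benzyloxy)benzoic acid | OC(=O)c1cc(OCc2ccccc2)c(OCc2ccccc2)c(OCc2ccccc2)c1 | starting material
15 | (E)-2-[3,4-bis(benzyloxy)phenyl]ethenyl 3,4,5-tris(benzyloxy)benzoate | O=C(O/C=C/c1ccc(OCc2ccccc2)c(OCc2ccccc2)c1)c1cc(OCc2ccccc2)c(OCc2ccccc2)c(OCc2ccccc2)c1 | intermediate
16 | (6E)-3,5-bis(benzyloxy)-6-{[(2R,3S)-5,7-bis(benzyloxy)-2-[3,4-bis(benzyloxy)phenyl]-3-(TBSO)chroman-8-yl]methylidene}cyclohexa-2,4-dien-1-one (not isolated) | O=C1C=C(OCc2ccccc2)C=C(OCc2ccccc2)/C1=C\c1c(OCc2ccccc2)cc(OCc2ccccc2)c2c1O[C@H](c1ccc(OCc3ccccc3)c(OCc3ccccc3)c1)[C@@H](O[Si](C)(C)C(C)(C)C)C2 | intermediate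
17 | (2R,3S,4S,2'R,3'S)-octa-O-benzyl-3'-O-TBS-procyanidin B3 3-O-[3,4,5-tris(benzyloxy)benzoate] | O=C(O[C@H]1[C@H](c2c(OCc3ccccc3)cc(OCc3ccccc3)c3c2O[C@H](c2ccc(OCc4ccccc4)c(OCc4ccccc4)c2)[C@@H](O[Si](C)(C)C(C)(C)C)C3)c2c(OCc3ccccc3)cc(OCc3ccccc3)cc2O[C@@H]1c1ccc(OCc2ccccc2)c(OCc2ccccc2)c1)c1cc(OCc2ccccc2)c(OCc2ccccc2)c(OCc2ccccc2)c1 | intermediate
18 | (2R,3S,4S,2'R,3'S)-octa-O-benzylprocyanidin B3 3-O-[3,4,5-tris(benzyloxy)benzoate], O3' free | O=C(O[C@H]1[C@H](c2c(OCc3ccccc3)cc(OCc3ccccc3)c3c2O[C@H](c2ccc(OCc4ccccc4)c(OCc4ccccc4)c2)[C@@H](O)C3)c2c(OCc3ccccc3)cc(OCc3ccccc3)cc2O[C@@H]1c1ccc(OCc2ccccc2)c(OCc2ccccc2)c1)c1cc(OCc2ccccc2)c(OCc2ccccc2)c(OCc2ccccc2)c1 | intermediate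
19 | tetradeca-O-benzyl procyanidin B3 3,3'-di-O-gallate | O=C(O[C@H]1[C@H](c2c(OCc3ccccc3)cc(OCc3ccccc3)c3c2O[C@H](c2ccc(OCc4ccccc4)c(OCc4ccccc4)c2)[C@@H](OC(=O)c2cc(OCc4ccccc4)c(OCc4ccccc4)c(OCc4ccccc4)c2)C3)c2c(OCc3ccccc3)cc(OCc3ccccc3)cc2O[C@@H]1c1ccc(OCc2ccccc2)c(OCc2ccccc2)c1)c1cc(OCc2ccccc2)c(OCc2ccccc2)c(OCc2ccccc2)c1 | intermediate
20 | procyanidin B3 3,3'-di-O-gallate, (2R,3S,4S,2'R,3'S) | O=C(O[C@H]1[C@H](c2c(O)cc(O)c3c2O[C@H](c2ccc(O)c(O)c2)[C@@H](OC(=O)c2cc(O)c(O)c(O)c2)C3)c2c(O)cc(O)cc2O[C@@H]1c1ccc(O)c(O)c1)c1cc(O)c(O)c(O)c1 | target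

**Step count and risks**

Total step count: 14. Longest linear sequence: 9 steps (1, 2, 3, 6, 7, 11, 12, 13, 14) from (+)-catechin.

**Step 11.**
- Reactivity: the heavily donor-substituted methide may be too stabilised to engage an alkene that the acyloxy group deactivates. Friedel–Crafts self-condensation through the free C6, C8 and C6' positions, or acid cleavage of the enol ester by the released water, could then take over.
- Selectivity: rotation about C4–C4a next to the C5 benzyloxy group can erode the 3,4-trans selectivity, and the facial selectivity may be poor.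
- Fallback: this gives up the cycloaddition and forms C4–C8' last by the established Lewis acid condensation of a C4-activated flavan with a flavan nucleophile. It sets out from 2. Benzylic oxidation with DDQ in the presence of 2-ethoxyethanol (CH2Cl2, rt) should give (2R,3S,4S)-5,7,3',4'-tetra-O-benzyl-4-(2-ethoxyethoxy)catechin F1. Steglich esterification with 14 should give its 3-O-[3,4,5-tris(benzyloxy)benzoate] F2. TMSOTf (CH2Cl2, −78 °C) with an excess of 3 as nucleophile should then join C4 to C8', the C3 ester shielding the beta face so that ring D enters alpha (3,4-trans). The route is rejoined at 17.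

**Step 6.**
- Risk: addition of a di-ortho-substituted aryllithium to a di-ortho-substituted, electron-rich aldehyde may be slow. Proton transfer from benzylic ether positions, followed by Wittig rearrangement or simple protonation of the carbanion, could then compete.
- Fallback: this forms C4–C4a instead of C4–C8' and sets out from 4. Bromine–lithium exchange (n-BuLi, THF, −78 °C) and quenching with DMF should give 3-O-TBS-5,7,3',4'-tetra-O-benzylcatechin-8-carbaldehyde F3. Commercial 3,5-bis(benzyloxy)phenol F4 is turned with EtMgBr into bromomagnesium 3,5-bis(benzyloxy)phenoxide F5. In toluene at rt this should add to F3 through a six-membered magnesium chelate, exclusively at the position ortho to the phenoxide oxygen. This ortho-specific hydroxyalkylation is a known reaction of aryloxymagnesium halides with aromatic aldehydes. The route is rejoined at 10, and 9 and step 7 are bypassed.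

**Step 7.**
- Risk: the liberated ortho-hydroxy carbinol may lose water prematurely during deprotection or chromatography and then oligomerise. The electron-rich phenoxide may also be allylated at carbon.
- Fallback: this unveils the phenol at the ketone oxidation level and sets out from 9. MnO2 (CH2Cl2, rt) should give the O-allyl benzophenone F6. Deallylation with Pd(PPh3)4 and morpholine should give the chelated, storable 2-hydroxybenzophenone F7. LiAlH4 (THF, −20 to 0 °C, kept cold to avoid over-reduction) should deliver the carbinol under basic conditions. It is taken on without chromatography, and the route is rejoined at 10.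

**Further compounds**

F1 | step 11 | (2R,3S,4S)-5,7,3',4'-tetra-O-benzyl-4-(2-ethoxyethoxy)catechin | O[C@H]1[C@@H](OCCOCC)c2c(OCc3ccccc3)cc(OCc3ccccc3)cc2O[C@@H]1c1ccc(OCc2ccccc2)c(OCc2ccccc2)c1
F2 | step 11 | (2R,3S,4S)-5,7,3',4'-tetra-O-benzyl-4-(2-ethoxyethoxy)catechin 3-O-[3,4,5-tris(benzyloxy)benzoate] | O=C(O[C@H]1[C@@H](OCCOCC)c2c(OCc3ccccc3)cc(OCc3ccccc3)cc2O[C@@H]1c1ccc(OCc2ccccc2)c(OCc2ccccc2)c1)c1cc(OCc2ccccc2)c(OCc2ccccc2)c(OCc2ccccc2)c1
F3 | step 6 | 3-O-TBS-5,7,3',4'-tetra-O-benzylcatechin-8-carbaldehyde (2R,3S) | CC(C)(C)[Si](C)(C)O[C@H]1Cc2c(OCc3ccccc3)cc(OCc3ccccc3)c(C=O)c2O[C@@H]1c1ccc(OCc2ccccc2)c(OCc2ccccc2)c1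
F4 | step 6 | 3,5-bis(benzyloxy)phenol (bought) | Oc1cc(OCc2ccccc2)cc(OCc2ccccc2)c1
F5 | step 6 | bromomagnesium 3,5-bis(benzyloxy)phenoxide | Br[Mg]Oc1cc(OCc2ccccc2)cc(OCc2ccccc2)c1
F6 | step 7 | [2-(allyloxy)-4,6-bis(benzyloxy)phenyl][(2R,3S)-5,7-bis(benzyloxy)-2-[3,4-bis(benzyloxy)phenyl]-3-(TBSO)chroman-8-yl]methanone | O=C(c1c(OCC=C)cc(OCc2ccccc2)cc1OCc1ccccc1)c1c(OCc2ccccc2)cc(OCc2ccccc2)c2c1O[C@H](c1ccc(OCc3ccccc3)c(OCc3ccccc3)c1)[C@@H](O[Si](C)(C)C(C)(C)C)C2
F7 | step 7 | [2,4-bis(benzyloxy)-6-hydroxyphenyl][(2R,3S)-5,7-bis(benzyloxy)-2-[3,4-bis(benzyloxy)phenyl]-3-(TBSO)chroman-8-yl]methanone | O=C(c1c(O)cc(OCc2ccccc2)cc1OCc1ccccc1)c1c(OCc2ccccc2)cc(OCc2ccccc2)c2c1O[C@H](c1ccc(OCc3ccccc3)c(OCc3ccccc3)c1)[C@@H](O[Si](C)(C)C(C)(C)C)C2
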